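## Analysis of the target

The target is an oxocane whose ring oxygen joins C6 and C12 of a C15 chain (C1 = alkyne CH). C6 carries the (Z)-pent-2-en-4-ynyl arm, C12 the 1-acetoxypropyl arm, C7 an acetate and C9/C10 a free diol. The six stereocentres are 6R,7R,9R,10S,12R,13S. The arms at C6 and C12 are cis across the ring oxygen and the C7 acetate is cis to the C6 arm. The C9/C10 hydroxyls are cis to each other on the opposite face (so C7/C9 are trans-1,3), and C12/C13 is an erythro pair. The terminal Z-enyne rules out hydrogenolysis and dissolving metals, and two secondary acetates next to a free diol invite acyl migration, so the acetates must go on last with the diol masked by an acid-labile group. The difficulty is the eight-membered ring (entropy and transannular strain on closure) together with six stereocentres on a flexible ring whose facial preferences are hard to predict. The strategy rests on C6 and C10: they are 1,5-related across the ring and both oxygenated, so they can be the two carbons of one alkene, C6 ending as a lactone carbonyl and C10 as a ketone. Joining them turns the oxocane into the perimeter of a 2-oxabicyclo[3.3.0]oct-1(5)-ene, with C7–C9 in a cyclopentene and C11–C12 in a dihydrofuran.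

## Retrosynthetic reasoning

**Acetates and diol (34 from 33, 32, 31).** The last step is hydrolysis of the anisylidene acetal of 33. Before it, the C7/C13 diol 32 is acetylated, and 32 comes from 31 by one fluoride treatment that removes both silyl ethers and the alkynyl silane. Nothing basic follows acetylation, so acyl migration has no opportunity.

**Enyne (31 from 29; 29 from 26 and 27).** The Z C3=C4 bond comes from syn hydroboration and protonolysis of the inner triple bond of silyl diyne 29. The C4–C5 bond is cut as an SN2 displacement of primary triflate 26 by diynide 28, made from 27. C5 is a primary, non-stereogenic carbon, and C1–C4 arrive in one piece.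

**C5–C6 (26 from 24; 24 from 21; 21 from 19).** C5 is removed as a methylene added to the C6 lactone carbonyl, and the C6–H bond is made by hydride delivery from silicon tethered to O7. A carbon nucleophile adding to a C6 oxocarbenium ion would have to enter syn to both the C7 oxygen and the C12 arm, which is the hindered face. The tether instead fixes C6 relative to C7 through a five-membered transition state and does not depend on ring conformation.

**Protecting-group switch (19, 18 from 17; 17 from 16).** Oxidation of the C9 PMB ether next to the free C10 hydroxyl ties the cis diol as an acetal. The same operation unmasks the C7 hydroxyl, which is needed first for the tether and later for the acetate. The C10 hydroxyl comes from chelation-controlled reduction of keto lactone 16 through the C9 ether.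

**Key disconnection (16 from 14).** C6 and C10 are reconnected as a tetrasubstituted enol ether. The forward reaction only has to cleave that one electron-rich alkene; no medium ring is closed end to end and no stereocentre is made.

**Enol ether (14 from 12; 12 from 11).** The enol ether arises by loss of methanol from cyclic methyl ketal 12 after silylation of its C13 hydroxyl (13). Ketal 12 comes from epoxy ketone 11: the C6 oxygen opens the epoxide at C12 with inversion. This one step forms the O–C12 bond, sets the erythro C12/C13 pair and leaves only the C13 oxygen free, so the two oxygens are differentiated without a protecting-group step. It also lets C6 be oxidised before any C12 hydroxyl exists.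

**Side chain (11 from 10; 10 from 9; 9 from 7 and 8).** The ketone comes from the alcohol, the epoxide from reagent-controlled epoxidation of the E alkene, and the E alkene from cross-metathesis of the allyl group of 7 with 8.

**Ring (7 from 5 and 6; 5 from 4; 4 from 3; 3 from 2; 2 from 1).** C10–C11 is made by anti opening of epoxide 5 with 6. The bis-ether 4 is C2-symmetric, so its alkene faces are equivalent and only one epoxide can form. Epoxide 5 itself has no symmetry and its two carbons differ, but both opening modes lead to the same 14 because C6 and C10 become sp2. The trans-diol 3 comes from 1 by Mitsunobu inversion and methanolysis, so C7 and C9 are taken from the chiral pool.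

## Alternatives that were turned down

**Alternative 1: Prins-ene closure.** The C11–C12 bond is cut. Forward, SnCl4 would ionise a C12 α-acetoxy ether and a terminal C10=C11 alkene would attack the oxocarbenium ion, with loss of a C9 proton, to give oxocene A1 (C6, C7, C12, C13 set, Z C9=C10).
- For it: the ring and the cis C6/C12 relationship are made in one convergent step, the C4–C5 unit is already in place, and the ring alkene sits where the diol is needed. On step count it is probably shorter than the chosen route.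
- Against it: the cis diol would have to come from dihydroxylation of a flexible oxocene on the face opposite three substituents, which is not secured by any neighbouring group. The closure also competes with other cation pathways and alternative proton loss.
- Comparison: the chosen route sets C10 by chelation to a fixed C9 centre and never closes a medium ring.

**Alternative 2: oxepane-to-oxocane ring expansion.** The O–C6 bond is cut back to an oxepane carrying an exocyclic C6 chloromethanesulfonate. Forward, Zn(OAc)2 in aqueous acetic acid would form a bicyclic oxonium ion, and acetate would open it at C7 to give oxocane A2.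
- For it: it is stronger than the chosen route on C6/C7, since one stereospecific step sets both centres and installs the C7 acetate directly.
- Against it: the oxepane precursor already needs five stereocentres. A2 carries benzyl ethers on C9/C10 that cannot be hydrogenolysed once the enyne is present, and the acetates would have to survive aldehyde formation, olefination and coupling.
- Comparison: the chosen route acetylates last and uses an acid-labile diol mask, at the price of a longer protecting-group sequence.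

**Alternative 3: Claisen ring expansion.** The C7–C8 bond is cut. Forward, a 2-methylene-4-vinyl-1,3-dioxane made by selenoxide elimination would rearrange to unsaturated lactone A3 (C12, C13 set, Z C9=C10, C6 lactone).
- For it: it gives the shortest access to an eight-membered lactone, again without end-to-end closure, and the lactone serves the same C6 tactics as used here.
- Against it: C7 (enolate hydroxylation) and C9/C10 (dihydroxylation) would all be introduced on the medium ring under control of the remote C12 centre only.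
- Comparison: it is shorter to the lactone, but the chosen route brings C7 and C9 with fixed configuration from the cyclopentenediol and sets C10 next to C9.

Key step: step 11

Abbreviations: PMB = 4-methoxybenzyl, TBS = tert-butyldimethylsilyl, TMS = trimethylsilyl, Tf = trifluoromethanesulfonyl, DDQ = 2,3-dichloro-5,6-dicyano-1,4-benzoquinone, CSA = camphorsulfonic acid, DMPU = N,N'-dimethylpropyleneurea.

Assumption: the acetal carbon of the 4-methoxybenzylidene group (18–33) is formed without control and is left undefined in names and SMILES, as are the ring-fusion centres of ozonide 15; both are lost later.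

## Route

Step 1
Reactants: 1 (1S,4R)-cis-4-acetoxycyclopent-2-en-1-ol
Product: 2 (1R,4R)-4-acetoxycyclopent-2-en-1-yl 4-nitrobenzoate
Conditions: 4-nitrobenzoic acid, PPh3, DIAD, THF, 0 °C → rt
Reagents that add atoms: 4-nitrobenzoic acid, OC(=O)c1ccc(cc1)[N+](=O)[O-]
Why: Mitsunobu reaction; the free allylic alcohol is displaced by the carboxylate with inversion (1S to 1R), turning the cis monoester into the trans diester.

Step 2
Reactants: 2 (1R,4R)-4-acetoxycyclopent-2-en-1-yl 4-nitrobenzoate
Product: 3 (1R,3R)-cyclopent-4-ene-1,3-diol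
Conditions: K2CO3 (cat.), MeOH, rt
Reagents that add atoms: none
Why: Base-catalysed transesterification removes both esters without touching the carbinol centres and gives the C2-symmetric trans-diol.

Step 3
Reactants: 3 (1R,3R)-cyclopent-4-ene-1,3-diol
Product: 4 (3R,5R)-3,5-bis(PMB-oxy)cyclopent-1-ene
Conditions: NaH, PMBCl, Bu4NI (cat.), DMF, 0 °C → rt
Reagents that add atoms: 4-methoxybenzyl chloride, COc1ccc(CCl)cc1
Why: Williamson etherification; PMB is chosen because the future C9 ether must chelate zinc in step 12 and be converted oxidatively into an acetal in step 13.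

Step 4
Reactants: 4 (3R,5R)-3,5-bis(PMB-oxy)cyclopent-1-ene
Product: 5 (1R,2R,4R,5S)-2,4-bis(PMB-oxy)-6-oxabicyclo[3.1.0]hexane
Conditions: mCPBA, NaHCO3, CH2Cl2, 0 °C → rt
Reagents that add atoms: 3-chloroperoxybenzoic acid, OOC(=O)c1cccc(Cl)c1
Why: Prilezhaev epoxidation; the two alkene faces of C2-symmetric 4 are equivalent, so a single epoxide should form.

Step 5
Reactants: 5 (1R,2R,4R,5S)-2,4-bis(PMB-oxy)-6-oxabicyclo[3.1.0]hexane; 6 allylmagnesium bromide
Product: 7 (1R,2R,3R,5R)-3,5-bis(PMB-oxy)-2-(prop-2-en-1-yl)cyclopentan-1-ol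
Conditions: 6 (3 equiv), CuI (10 mol%), THF, –30 → 0 °C; aq. NH4Cl
Reagents that add atoms: none
Why: Copper-catalysed anti (SN2) epoxide opening; the Grignard reagent should attack the carbon whose neighbouring ether lies on the epoxide face, away from its own trajectory, giving the all-trans alcohol. Attack at the other carbon would give only a C6/C10 diastereomer that converges on 14, because both centres become sp2.

Step 6
Reactants: 7 (1R,2R,3R,5R)-3,5-bis(PMB-oxy)-2-(prop-2-en-1-yl)cyclopentan-1-ol; 8 (Z)-hex-3-ene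
Product: 9 (1R,2R,3R,5R)-3,5-bis(PMB-oxy)-2-[(2E)-pent-2-en-1-yl]cyclopentan-1-ol
Conditions: RuCl2(=CHPh)(H2IMes)(PCy3) (second-generation Grubbs catalyst, 5 mol%), 8 (10 equiv), CH2Cl2, 40 °C
Reagents that add atoms: none
Why: Olefin cross-metathesis of a terminal alkene with an excess of a symmetrical internal alkene; equilibration should favour the E alkene and but-1-ene leaves as a gas. Residual Z isomer is a poor substrate in step 7 and should be removed there.

Step 7
Reactants: 9 (1R,2R,3R,5R)-3,5-bis(PMB-oxy)-2-[(2E)-pent-2-en-1-yl]cyclopentan-1-ol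
Product: 10 (1R,2R,3R,5R)-2-{[(2S,3S)-3-ethyloxiran-2-yl]methyl}-3,5-bis(PMB-oxy)cyclopentan-1-ol
Conditions: L-fructose-derived Shi ketone (0.3 equiv), KHSO5 (as 2KHSO5·KHSO4·K2SO4), K2CO3, Bu4NHSO4, Na2B4O7 buffer, MeCN–CH2(OMe)2–H2O, 0 °C
Reagents that add atoms: potassium peroxymonosulfate, [K+].[O-]S(=O)(=O)OO
Why: Shi asymmetric epoxidation; the chiral dioxirane transfers oxygen to the E alkene through the spiro transition state under reagent control. The D-fructose ketone gives the (R,R) series, so its enantiomer is used for the (12S,13S) epoxide.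

Step 8
Reactants: 10 (1R,2R,3R,5R)-2-{[(2S,3S)-3-ethyloxiran-2-yl]methyl}-3,5-bis(PMB-oxy)cyclopentan-1-ol
Product: 11 (2S,3R,5R)-2-{[(2S,3S)-3-ethyloxiran-2-yl]methyl}-3,5-bis(PMB-oxy)cyclopentan-1-one
Conditions: Dess–Martin periodinane, NaHCO3, CH2Cl2, 0 °C → rt
Reagents that add atoms: none
Why: Dess–Martin oxidation under buffered, non-basic conditions leaves the epoxide and PMB ethers intact and does not expose the β-alkoxy ketone to base. C6 is oxidised while C12 is still masked in the epoxide, so no second secondary alcohol competes.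

Step 9
Reactants: 11 (2S,3R,5R)-2-{[(2S,3S)-3-ethyloxiran-2-yl]methyl}-3,5-bis(PMB-oxy)cyclopentan-1-one
Product: 12 (1S)-1-[(2R,3aS,4R,6R,6aS)-6a-methoxy-4,6-bis(PMB-oxy)hexahydro-2H-cyclopenta[b]furan-2-yl]propan-1-ol
Conditions: CSA (10 mol%), MeOH, 0 °C; Et3N
Reagents that add atoms: methanol, CO
Why: Acid-catalysed epoxy ketone to ketal cascade; the C6 oxygen (as hemiketal) opens the activated epoxide at C12 in the 5-exo mode with inversion (12S to 12R) and methanol caps C6. This gives the cis-fused ketal with the erythro C12/C13 pair and only the C13 hydroxyl free.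

Step 10
Reactants: 12 (1S)-1-[(2R,3aS,4R,6R,6aS)-6a-methoxy-4,6-bis(PMB-oxy)hexahydro-2H-cyclopenta[b]furan-2-yl]propan-1-ol
Product: 14 tert-butyl{(1S)-1-[(2R,4R,6R)-4,6-bis(PMB-oxy)-3,4,5,6-tetrahydro-2H-cyclopenta[b]furan-2-yl]propoxy}dimethylsilane, via silyl ether 13 (not isolated)
Conditions: TBSOTf (2.5 equiv), Et3N, CH2Cl2, –78 → 0 °C
Reagents that add atoms: tert-butyldimethylsilyl trifluoromethanesulfonate, CC(C)(C)[Si](C)(C)OS(=O)(=O)C(F)(F)F
Why: The silyl triflate first silylates the C13 hydroxyl, then activates the ketal methoxy group; the five-membered oxocarbenium ion loses the C10 proton to the amine (silyl triflate–amine ketal-to-enol-ether elimination). The ring-fusion alkene is expected because it is the more substituted enol ether and carries no second oxygen; 14 is acid-sensitive and is used at once.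

Step 11
Reactants: 14 tert-butyl{(1S)-1-[(2R,4R,6R)-4,6-bis(PMB-oxy)-3,4,5,6-tetrahydro-2H-cyclopenta[b]furan-2-yl]propoxy}dimethylsilane
Product: 16 (3R,5R,8R)-3,5-bis(PMB-oxy)-8-[(1S)-1-(TBS-oxy)propyl]oxocane-2,6-dione, via ozonide 15 (not isolated)
Conditions: O3 (1 equiv, dosed as a cold solution), CH2Cl2, –78 °C; PPh3, –78 °C → rt
Reagents that add atoms: ozone, [O-][O+]=O
Why: Ozone adds as a 1,3-dipole to the C6=C10 bond, the only strongly nucleophilic π bond of 14, and the primary ozonide fragments so that C6 keeps the ring oxygen as an ester carbonyl while C10 leaves as a carbonyl oxide; both ends stay tethered and recombine to ozonide 15, which PPh3 reduces to keto lactone 16. The closest known reaction type is the ozone or peracid cleavage of ring-fusion enol ethers of the hexahydrobenzofuran and tetrahydrochroman type to medium-ring keto lactones. The oxocane is not closed by a cyclisation: it is the perimeter of the 5,5-bicycle and is released when the shared C6=C10 bond is cut, so no end-to-end closure has to compete with oligomerisation. No stereocentre is formed, and C7, C9, C12 and C13 are spectators under the cold, neutral conditions. The selectivity needed is chemoselectivity over the two anisyl rings, which the far higher reactivity of the tetrasubstituted enol ether should secure when ozone is limited to one equivalent at –78 °C. Work-up must stay neutral because 16 carries the C12 acyloxy group β to the C10 ketone and would open by E1cB elimination with base; it is reduced in step 12 without purification.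

Step 12
Reactants: 16 (3R,5R,8R)-3,5-bis(PMB-oxy)-8-[(1S)-1-(TBS-oxy)propyl]oxocane-2,6-dione
Product: 17 (3R,5R,6S,8R)-6-hydroxy-3,5-bis(PMB-oxy)-8-[(1S)-1-(TBS-oxy)propyl]oxocan-2-one
Conditions: Zn(BH4)2, Et2O, –40 °C; pH 7 buffer
Reagents that add atoms: none
Why: Chelation-controlled (Cram chelate) reduction; zinc bridges the C10 carbonyl and the C9 PMB ether oxygen, and hydride enters from the face away from C8, the ring periphery. This places the new hydroxyl cis to the C9 oxygen (10S); the lactone is not reduced at this temperature and 17 is carried on at once.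

Step 13
Reactants: 17 (3R,5R,6S,8R)-6-hydroxy-3,5-bis(PMB-oxy)-8-[(1S)-1-(TBS-oxy)propyl]oxocan-2-one
Product: 18 (3R,5R,6S,8R)-3-hydroxy-5,6-[(4-methoxybenzylidene)dioxy]-8-[(1S)-1-(TBS-oxy)propyl]oxocan-2-one
Conditions: DDQ (2.4 equiv), 4 Å MS, CH2Cl2, 0 °C; then aq. NaHCO3
Reagents that add atoms: none
Why: DDQ oxidises each PMB ether to its benzylic oxocarbenium ion (oxidative acetalisation of a PMB ether by a neighbouring hydroxyl). At C9 the cis C10 hydroxyl captures the ion as a five-membered acetal; at C7 no hydroxyl is within reach (the C10 oxygen is on the other face), so that ion is hydrolysed on work-up to the C7 alcohol. One operation thus masks the diol, removes the free hydroxyl opposite the lactone and frees O7.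

Step 14
Reactants: 18 (3R,5R,6S,8R)-3-hydroxy-5,6-[(4-methoxybenzylidene)dioxy]-8-[(1S)-1-(TBS-oxy)propyl]oxocan-2-one
Product: 19 (3R,5R,6S,8R)-5,6-[(4-methoxybenzylidene)dioxy]-8-[(1S)-1-(TBS-oxy)propyl]-3-(TMS-oxy)oxocan-2-one
Conditions: TMSCl, imidazole, CH2Cl2, 0 °C
Reagents that add atoms: chlorotrimethylsilane, C[Si](C)(C)Cl
Why: Silylation masks the hydroxyl during methylenation; TMS is chosen because it is later removed by K2CO3 in MeOH without touching the TBS ether or an enol ether.

Step 15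
Reactants: 19 (3R,5R,6S,8R)-5,6-[(4-methoxybenzylidene)dioxy]-8-[(1S)-1-(TBS-oxy)propyl]-3-(TMS-oxy)oxocan-2-one
Product: 21 (3R,5R,6S,8R)-5,6-[(4-methoxybenzylidene)dioxy]-2-methylidene-8-[(1S)-1-(TBS-oxy)propyl]oxocan-3-ol, via silylated enol ether 20 (not isolated)
Conditions: Cp2TiMe2 (3 equiv), toluene, 70 °C, dark; then K2CO3, MeOH, 0 °C
Reagents that add atoms: dimethyltitanocene (supplies the C5 methylene), [CH3-].[CH3-].[Ti+4].c1cc[cH-]c1.c1cc[cH-]c1
Why: Petasis methylenation; thermally generated Cp2Ti=CH2 converts the lactone carbonyl into the exocyclic enol ether under non-acidic conditions that spare the acetal and silyl ethers. Methanolysis of the TMS ether then frees O7 for the tether.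

Step 16
Reactants: 21 (3R,5R,6S,8R)-5,6-[(4-methoxybenzylidene)dioxy]-2-methylidene-8-[(1S)-1-(TBS-oxy)propyl]oxocan-3-ol
Product: 24 (2R,3R,5R,6S,8R)-2-(hydroxymethyl)-5,6-[(4-methoxybenzylidene)dioxy]-8-[(1S)-1-(TBS-oxy)propyl]oxocan-3-ol, via dimethylsilyl ether 22 (not isolated), via cyclic siloxane 23 (not isolated)
Conditions: (HMe2Si)2NH, rt; Pt2[(CH2=CHSiMe2)2O]3 (Karstedt catalyst, zerovalent platinum, 1 mol%), toluene, 60 °C; then 30% H2O2, KF, KHCO3, THF–MeOH, rt
Reagents that add atoms: hydrogen peroxide (the C5 oxygen), OO; 1,1,3,3-tetramethyldisilazane (silicon of 22 and 23 only), C[SiH](C)N[SiH](C)C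
Why: Hydroxy-directed intramolecular hydrosilylation of an α-hydroxy enol ether; the O7–SiMe2H group adds across C5=C6 through a five-membered oxasilacycle (Si to C5, H to C6), which gives the 2,3-syn arrangement of O1 and O7, that is C5 cis to O7 on the ring (6R). Tamao–Fleming oxidation then converts the C5–Si bond into the primary alcohol with retention.

Step 17
Reactants: 24 (2R,3R,5R,6S,8R)-2-(hydroxymethyl)-5,6-[(4-methoxybenzylidene)dioxy]-8-[(1S)-1-(TBS-oxy)propyl]oxocan-3-ol
Product: 26 {(2R,3R,5R,6S,8R)-5,6-[(4-methoxybenzylidene)dioxy]-3-(TBS-oxy)-8-[(1S)-1-(TBS-oxy)propyl]oxocan-2-yl}methyl trifluoromethanesulfonate, via hydroxy triflate 25 (not isolated)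
Conditions: Tf2O, 2,6-lutidine, CH2Cl2, –78 °C; then TBSOTf, –78 → 0 °C
Reagents that add atoms: trifluoromethanesulfonic anhydride, O=S(=O)(OS(=O)(=O)C(F)(F)F)C(F)(F)F; tert-butyldimethylsilyl trifluoromethanesulfonate, CC(C)(C)[Si](C)(C)OS(=O)(=O)C(F)(F)F
Why: Triflic anhydride reacts selectively with the primary alcohol at –78 °C, and the secondary C7 hydroxyl is silylated in the same flask, so the sensitive triflate is handled only once and used crude.

Step 18
Reactants: 26 {(2R,3R,5R,6S,8R)-5,6-[(4-methoxybenzylidene)dioxy]-3-(TBS-oxy)-8-[(1S)-1-(TBS-oxy)propyl]oxocan-2-yl}methyl trifluoromethanesulfonate; 27 1,4-bis(trimethylsilyl)buta-1,3-diyne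
Product: 29 (2R,3R,5R,6S,8R)-5,6-[(4-methoxybenzylidene)dioxy]-3-(TBS-oxy)-8-[(1S)-1-(TBS-oxy)propyl]-2-[5-(trimethylsilyl)penta-2,4-diyn-1-yl]oxocane, via lithium diynide 28 (not isolated)
Conditions: 27, MeLi·LiBr, THF, rt; then 26, DMPU, –78 → –20 °C
Reagents that add atoms: none
Why: Mono-desilylation of 27 by MeLi gives diynide 28, whose SN2 displacement of the primary triflate forms C4–C5 and brings in C1–C4 in one piece; the polar cosolvent should favour substitution over elimination.

Step 19
Reactants: 29 (2R,3R,5R,6S,8R)-5,6-[(4-methoxybenzylidene)dioxy]-3-(TBS-oxy)-8-[(1S)-1-(TBS-oxy)propyl]-2-[5-(trimethylsilyl)penta-2,4-diyn-1-yl]oxocane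
Product: 31 (2R,3R,5R,6S,8R)-5,6-[(4-methoxybenzylidene)dioxy]-3-(TBS-oxy)-8-[(1S)-1-(TBS-oxy)propyl]-2-[(2Z)-5-(trimethylsilyl)pent-2-en-4-yn-1-yl]oxocane, via alkenylborane 30 (not isolated)
Conditions: Sia2BH (from BH3·SMe2 and 2-methylbut-2-ene), THF, 0 °C; then AcOH, 0 °C → rt
Reagents that add atoms: none
Why: Monohydroboration of a 1-silyl-1,3-diyne; the dialkylborane adds syn to the alkyl-substituted triple bond (boron at C3), the silyl-capped alkyne being shielded. Protonolysis of the alkenyl–boron bond by acetic acid with retention gives the Z alkene.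

Step 20
Reactants: 31 (2R,3R,5R,6S,8R)-5,6-[(4-methoxybenzylidene)dioxy]-3-(TBS-oxy)-8-[(1S)-1-(TBS-oxy)propyl]-2-[(2Z)-5-(trimethylsilyl)pent-2-en-4-yn-1-yl]oxocane
Product: 32 (2R,3R,5R,6S,8R)-8-[(1S)-1-hydroxypropyl]-5,6-[(4-methoxybenzylidene)dioxy]-2-[(2Z)-pent-2-en-4-yn-1-yl]oxocan-3-ol
Conditions: Bu4NF, THF, 0 °C → rt
Reagents that add atoms: none
Why: Fluoride cleaves both TBS ethers and the alkynyl silane in one operation; the acetal and the Z-enyne are stable to fluoride.

Step 21
Reactants: 32 (2R,3R,5R,6S,8R)-8-[(1S)-1-hydroxypropyl]-5,6-[(4-methoxybenzylidene)dioxy]-2-[(2Z)-pent-2-en-4-yn-1-yl]oxocan-3-ol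
Product: 33 (2R,3R,5R,6S,8R)-8-[(1S)-1-acetoxypropyl]-5,6-[(4-methoxybenzylidene)dioxy]-2-[(2Z)-pent-2-en-4-yn-1-yl]oxocan-3-yl acetate
Conditions: Ac2O, pyridine, DMAP, CH2Cl2, rt
Reagents that add atoms: acetic anhydride, CC(=O)OC(C)=O
Why: Standard acylation of the two secondary alcohols; C9 and C10 are masked, so there is no regiochemical issue.

Step 22
Reactants: 33 (2R,3R,5R,6S,8R)-8-[(1S)-1-acetoxypropyl]-5,6-[(4-methoxybenzylidene)dioxy]-2-[(2Z)-pent-2-en-4-yn-1-yl]oxocan-3-yl acetate
Product: 34 (2R,3R,5R,6S,8R)-8-[(1S)-1-acetoxypropyl]-5,6-dihydroxy-2-[(2Z)-pent-2-en-4-yn-1-yl]oxocan-3-yl acetate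
Conditions: AcOH–THF–H2O (3:1:1), 40 °C
Reagents that add atoms: none
Why: Mild aqueous acid hydrolyses the electron-rich benzylidene acetal; the acetates and the enyne should survive, and the acidic medium disfavours acyl migration to the freed diol.

## Compound list

1 | (1S,4R)-cis-4-acetoxycyclopent-2-en-1-ol | C1=C[C@@H](O)C[C@H]1OC(C)=O | starting material
2 | (1R,4R)-4-acetoxycyclopent-2-en-1-yl 4-nitrobenzoate | C1=C[C@H](OC(=O)c2ccc(cc2)[N+](=O)[O-])C[C@H]1OC(C)=O | intermediate
3 | (1R,3R)-cyclopent-4-ene-1,3-diol | C1=C[C@H](O)C[C@H]1O | intermediate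
4 | (3R,5R)-3,5-bis(PMB-oxy)cyclopent-1-ene | C1=C[C@H](OCc2ccc(OC)cc2)C[C@H]1OCc3ccc(OC)cc3 | intermediate
5 | (1R,2R,4R,5S)-2,4-bis(PMB-oxy)-6-oxabicyclo[3.1.0]hexane | C1[C@@H](OCc2ccc(OC)cc2)[C@H]3O[C@H]3[C@@H]1OCc4ccc(OC)cc4 | intermediate
6 | allylmagnesium bromide | C=CC[Mg]Br | starting material
7 | (1R,2R,3R,5R)-3,5-bis(PMB-oxy)-2-(prop-2-en-1-yl)cyclopentan-1-ol | C=CC[C@H]1[C@H](OCc2ccc(OC)cc2)C[C@@H](OCc2ccc(OC)cc2)[C@@H]1O | intermediate
8 | (Z)-hex-3-ene | CC/C=C\CC | starting material
9 | (1R,2R,3R,5R)-3,5-bis(PMB-oxy)-2-[(2E)-pent-2-en-1-yl]cyclopentan-1-ol | CC/C=C/C[C@H]1[C@H](OCc2ccc(OC)cc2)C[C@@H](OCc2ccc(OC)cc2)[C@@H]1O | intermediate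
10 | (1R,2R,3R,5R)-2-{[(2S,3S)-3-ethyloxiran-2-yl]methyl}-3,5-bis(PMB-oxy)cyclopentan-1-ol | CC[C@@H]1O[C@H]1C[C@H]2[C@H](OCc3ccc(OC)cc3)C[C@@H](OCc3ccc(OC)cc3)[C@@H]2O | intermediate
11 | (2S,3R,5R)-2-{[(2S,3S)-3-ethyloxiran-2-yl]methyl}-3,5-bis(PMB-oxy)cyclopentan-1-one | CC[C@@H]1O[C@H]1C[C@H]2[C@H](OCc3ccc(OC)cc3)C[C@@H](OCc3ccc(OC)cc3)C2=O | intermediate
12 | (1S)-1-[(2R,3aS,4R,6R,6aS)-6a-methoxy-4,6-bis(PMB-oxy)hexahydro-2H-cyclopenta[b]furan-2-yl]propan-1-ol | CC[C@H](O)[C@H]1C[C@H]2[C@H](OCc3ccc(OC)cc3)C[C@@H](OCc3ccc(OC)cc3)[C@@]2(OC)O1 | intermediate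
13 | TBS ether of 12 at the C13 hydroxyl (not isolated) | CC[C@H](O[Si](C)(C)C(C)(C)C)[C@H]1C[C@H]2[C@H](OCc3ccc(OC)cc3)C[C@@H](OCc3ccc(OC)cc3)[C@@]2(OC)O1 | intermediate
14 | tert-butyl{(1S)-1-[(2R,4R,6R)-4,6-bis(PMB-oxy)-3,4,5,6-tetrahydro-2H-cyclopenta[b]furan-2-yl]propoxy}dimethylsilane | CC[C@H](O[Si](C)(C)C(C)(C)C)[C@H]1CC2=C(O1)[C@H](OCc3ccc(OC)cc3)C[C@H]2OCc4ccc(OC)cc4 | intermediate
15 | ozonide of 14: 1,2,4-trioxolane spanning C6 and C10, ring-fusion centres unassigned (not isolated) | CC[C@H](O[Si](C)(C)C(C)(C)C)[C@H]1CC23OOC(O2)(O1)[C@H](OCc4ccc(OC)cc4)C[C@H]3OCc5ccc(OC)cc5 | intermediate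
16 | (3R,5R,8R)-3,5-bis(PMB-oxy)-8-[(1S)-1-(TBS-oxy)propyl]oxocane-2,6-dione | CC[C@H](O[Si](C)(C)C(C)(C)C)[C@H]1CC(=O)[C@H](OCc2ccc(OC)cc2)C[C@@H](OCc2ccc(OC)cc2)C(=O)O1 | intermediate
17 | (3R,5R,6S,8R)-6-hydroxy-3,5-bis(PMB-oxy)-8-[(1S)-1-(TBS-oxy)propyl]oxocan-2-one | CC[C@H](O[Si](C)(C)C(C)(C)C)[C@H]1C[C@H](O)[C@H](OCc2ccc(OC)cc2)C[C@@H](OCc2ccc(OC)cc2)C(=O)O1 | intermediate
18 | (3R,5R,6S,8R)-3-hydroxy-5,6-[(4-methoxybenzylidene)dioxy]-8-[(1S)-1-(TBS-oxy)propyl]oxocan-2-one | CC[C@H](O[Si](C)(C)C(C)(C)C)[C@H]1C[C@@H]2OC(c3ccc(OC)cc3)O[C@@H]2C[C@@H](O)C(=O)O1 | intermediate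
19 | (3R,5R,6S,8R)-5,6-[(4-methoxybenzylidene)dioxy]-8-[(1S)-1-(TBS-oxy)propyl]-3-(TMS-oxy)oxocan-2-one | CC[C@H](O[Si](C)(C)C(C)(C)C)[C@H]1C[C@@H]2OC(c3ccc(OC)cc3)O[C@@H]2C[C@@H](O[Si](C)(C)C)C(=O)O1 | intermediate
20 | 2-methylidene analogue of 19 with the TMS ether in place (not isolated) | CC[C@H](O[Si](C)(C)C(C)(C)C)[C@H]1C[C@@H]2OC(c3ccc(OC)cc3)O[C@@H]2C[C@@H](O[Si](C)(C)C)C(=C)O1 | intermediate
21 | (3R,5R,6S,8R)-5,6-[(4-methoxybenzylidene)dioxy]-2-methylidene-8-[(1S)-1-(TBS-oxy)propyl]oxocan-3-ol | CC[C@H](O[Si](C)(C)C(C)(C)C)[C@H]1C[C@@H]2OC(c3ccc(OC)cc3)O[C@@H]2C[C@@H](O)C(=C)O1 | intermediate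
22 | O7-dimethylsilyl ether of 21 (not isolated) | CC[C@H](O[Si](C)(C)C(C)(C)C)[C@H]1C[C@@H]2OC(c3ccc(OC)cc3)O[C@@H]2C[C@@H](O[SiH](C)C)C(=C)O1 | intermediate
23 | cyclic siloxane: 2,2-dimethyl-1-oxa-2-silacyclopentane fused at C6–C7 (O7–Si–C5), H6 cis to H7 (not isolated) | CC[C@H](O[Si](C)(C)C(C)(C)C)[C@H]1C[C@@H]2OC(c3ccc(OC)cc3)O[C@@H]2C[C@H]4O[Si](C)(C)C[C@H]4O1 | intermediate
24 | (2R,3R,5R,6S,8R)-2-(hydroxymethyl)-5,6-[(4-methoxybenzylidene)dioxy]-8-[(1S)-1-(TBS-oxy)propyl]oxocan-3-ol | CC[C@H](O[Si](C)(C)C(C)(C)C)[C@H]1C[C@@H]2OC(c3ccc(OC)cc3)O[C@@H]2C[C@@H](O)[C@@H](CO)O1 | intermediate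
25 | primary triflate of 24 with the C7 hydroxyl free (not isolated) | CC[C@H](O[Si](C)(C)C(C)(C)C)[C@H]1C[C@@H]2OC(c3ccc(OC)cc3)O[C@@H]2C[C@@H](O)[C@@H](COS(=O)(=O)C(F)(F)F)O1 | intermediate
26 | {(2R,3R,5R,6S,8R)-5,6-[(4-methoxybenzylidene)dioxy]-3-(TBS-oxy)-8-[(1S)-1-(TBS-oxy)propyl]oxocan-2-yl}methyl trifluoromethanesulfonate | CC[C@H](O[Si](C)(C)C(C)(C)C)[C@H]1C[C@@H]2OC(c3ccc(OC)cc3)O[C@@H]2C[C@@H](O[Si](C)(C)C(C)(C)C)[C@@H](COS(=O)(=O)C(F)(F)F)O1 | intermediate
27 | 1,4-bis(trimethylsilyl)buta-1,3-diyne | C[Si](C)(C)C#CC#C[Si](C)(C)C | starting material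
28 | lithium 4-(trimethylsilyl)buta-1,3-diyn-1-ide (not isolated) | [Li]C#CC#C[Si](C)(C)C | intermediate
29 | (2R,3R,5R,6S,8R)-5,6-[(4-methoxybenzylidene)dioxy]-3-(TBS-oxy)-8-[(1S)-1-(TBS-oxy)propyl]-2-[5-(trimethylsilyl)penta-2,4-diyn-1-yl]oxocane | CC[C@H](O[Si](C)(C)C(C)(C)C)[C@H]1C[C@@H]2OC(c3ccc(OC)cc3)O[C@@H]2C[C@@H](O[Si](C)(C)C(C)(C)C)[C@@H](CC#CC#C[Si](C)(C)C)O1 | intermediate
30 | C3-bis(3-methylbutan-2-yl)boryl (Z)-alkene from syn addition to 29 (not isolated) | CC[C@H](O[Si](C)(C)C(C)(C)C)[C@H]1C[C@@H]2OC(c3ccc(OC)cc3)O[C@@H]2C[C@@H](O[Si](C)(C)C(C)(C)C)[C@@H](C/C=C(B(C(C)C(C)C)C(C)C(C)C)\C#C[Si](C)(C)C)O1 | intermediate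
31 | (2R,3R,5R,6S,8R)-5,6-[(4-methoxybenzylidene)dioxy]-3-(TBS-oxy)-8-[(1S)-1-(TBS-oxy)propyl]-2-[(2Z)-5-(trimethylsilyl)pent-2-en-4-yn-1-yl]oxocane | CC[C@H](O[Si](C)(C)C(C)(C)C)[C@H]1C[C@@H]2OC(c3ccc(OC)cc3)O[C@@H]2C[C@@H](O[Si](C)(C)C(C)(C)C)[C@@H](C/C=C\C#C[Si](C)(C)C)O1 | intermediate
32 | (2R,3R,5R,6S,8R)-8-[(1S)-1-hydroxypropyl]-5,6-[(4-methoxybenzylidene)dioxy]-2-[(2Z)-pent-2-en-4-yn-1-yl]oxocan-3-ol | CC[C@H](O)[C@H]1C[C@@H]2OC(c3ccc(OC)cc3)O[C@@H]2C[C@@H](O)[C@@H](C/C=C\C#C)O1 | intermediate
33 | (2R,3R,5R,6S,8R)-8-[(1S)-1-acetoxypropyl]-5,6-[(4-methoxybenzylidene)dioxy]-2-[(2Z)-pent-2-en-4-yn-1-yl]oxocan-3-yl acetate | CC[C@H](OC(C)=O)[C@H]1C[C@@H]2OC(c3ccc(OC)cc3)O[C@@H]2C[C@@H](OC(C)=O)[C@@H](C/C=C\C#C)O1 | intermediate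
34 | (2R,3R,5R,6S,8R)-8-[(1S)-1-acetoxypropyl]-5,6-dihydroxy-2-[(2Z)-pent-2-en-4-yn-1-yl]oxocan-3-yl acetate | C#C/C=C\C[C@H]1O[C@@H]([C@H](CC)OC(C)=O)C[C@H](O)[C@H](O)C[C@H]1OC(C)=O | target

## Step count and least certain steps

Total step count: 22. Longest linear sequence: 22 steps (1 to 34); 6, 8 and 27 are bought.

**Step 11 (key step).** The most likely failure is loss of chemoselectivity: ozone in local excess could oxidise the anisyl ethers, or the ozonide could fragment during reduction with loss of the C12 acyloxy group from the β-acyloxy ketone. Fallback, from 14 to 16: dihydroxylate the enol ether with OsO4 (cat.) and N-methylmorpholine N-oxide to the ring-fusion cis-diol (2R,4R,6R)-4,6-bis(PMB-oxy)-2-[(1S)-1-(TBS-oxy)propyl]hexahydro-2H-cyclopenta[b]furan-3a,6a-diol F1, then cleave the glycol with Pb(OAc)4 in CH2Cl2. This makes the same two carbonyls in two mild stages without a peroxidic intermediate and returns to the route at 16.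

**Step 10.** Proton loss from the oxocarbenium ion could go toward C7 instead of C10, or excess silyl triflate could ionise the doubly allylic PMB ethers of the product. Fallback, from 12 to 14: silylate with TBSCl and imidazole and isolate 13, hydrolyse the ketal with aqueous acetic acid to the hemiketal (2R,3aS,4R,6R,6aS)-4,6-bis(PMB-oxy)-2-[(1S)-1-(TBS-oxy)propyl]hexahydro-2H-cyclopenta[b]furan-6a-ol F2, then dehydrate F2 with pyridinium p-toluenesulfonate and 4 Å MS in warm benzene. Under these equilibrating weak-acid conditions the ring-fusion enol ether should be the thermodynamic product, and the route is rejoined at 14.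

**Step 12.** The new C10 hydroxyl sits directly across the ring from the lactone carbonyl, so transannular acyl transfer to a six-membered lactone (ring contraction) is the main danger; poor facial selectivity is the second. Fallback, from 16 to 18: reduce as before, extract cold and silylate at once with N-(trimethylsilyl)imidazole to the C10 TMS ether of 17 F3; treat F3 with DDQ under anhydrous conditions, where the silyl ether oxygen captures the C9 benzylic cation with loss of the silyl group, giving 18 without a free C10 hydroxyl ever being stored.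

**Step 13.** The C7 ether next to the lactone carbonyl may oxidise more slowly than the C9 ether, and excess oxidant may over-oxidise the new acetal to a hydroxy anisoate. Fallback, from 17 to 18: cleave both PMB ethers with DDQ in CH2Cl2–pH 7 buffer to (3R,5R,6S,8R)-3,5,6-trihydroxy-8-[(1S)-1-(TBS-oxy)propyl]oxocan-2-one F4 and at once acetalise with 4-methoxybenzaldehyde dimethyl acetal and pyridinium p-toluenesulfonate. The cis-vicinal C9/C10 diol should form the five-membered acetal in preference to the trans-1,3 pair, returning to 18.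

**Step 18.** The β-alkoxy primary triflate may eliminate to the exocyclic enol ether, or the diynide may prove too weak a nucleophile. Fallback, from 26 to 29: displace the triflate with the more nucleophilic lithium (trimethylsilyl)acetylide in THF–DMPU to the C5 propargyl silane F5, remove the silyl group with K2CO3 in MeOH to the terminal alkyne F6, and extend F6 by Cadiot–Chodkiewicz coupling with (bromoethynyl)trimethylsilane (CuCl, NH2OH·HCl, BuNH2) to 29.

## Further compounds

F1 | step 11 | (2R,4R,6R)-4,6-bis(PMB-oxy)-2-[(1S)-1-(TBS-oxy)propyl]hexahydro-2H-cyclopenta[b]furan-3a,6a-diol (cis-diol, ring-fusion centres unassigned) | CC[C@H](O[Si](C)(C)C(C)(C)C)[C@H]1CC2(O)C(O)(O1)[C@H](OCc3ccc(OC)cc3)C[C@H]2OCc4ccc(OC)cc4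
F2 | step 10 | (2R,3aS,4R,6R,6aS)-4,6-bis(PMB-oxy)-2-[(1S)-1-(TBS-oxy)propyl]hexahydro-2H-cyclopenta[b]furan-6a-ol | CC[C@H](O[Si](C)(C)C(C)(C)C)[C@H]1C[C@H]2[C@H](OCc3ccc(OC)cc3)C[C@@H](OCc3ccc(OC)cc3)[C@@]2(O)O1
F3 | step 12 | (3R,5R,6S,8R)-3,5-bis(PMB-oxy)-8-[(1S)-1-(TBS-oxy)propyl]-6-(TMS-oxy)oxocan-2-one | CC[C@H](O[Si](C)(C)C(C)(C)C)[C@H]1C[C@H](O[Si](C)(C)C)[C@H](OCc2ccc(OC)cc2)C[C@@H](OCc2ccc(OC)cc2)C(=O)O1
F4 | step 13 | (3R,5R,6S,8R)-3,5,6-trihydroxy-8-[(1S)-1-(TBS-oxy)propyl]oxocan-2-one | CC[C@H](O[Si](C)(C)C(C)(C)C)[C@H]1C[C@H](O)[C@H](O)C[C@@H](O)C(=O)O1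
F5 | step 18 | (2R,3R,5R,6S,8R)-5,6-[(4-methoxybenzylidene)dioxy]-3-(TBS-oxy)-8-[(1S)-1-(TBS-oxy)propyl]-2-[3-(trimethylsilyl)prop-2-yn-1-yl]oxocane | CC[C@H](O[Si](C)(C)C(C)(C)C)[C@H]1C[C@@H]2OC(c3ccc(OC)cc3)O[C@@H]2C[C@@H](O[Si](C)(C)C(C)(C)C)[C@@H](CC#C[Si](C)(C)C)O1
F6 | step 18 | (2R,3R,5R,6S,8R)-5,6-[(4-methoxybenzylidene)dioxy]-2-(prop-2-yn-1-yl)-3-(TBS-oxy)-8-[(1S)-1-(TBS-oxy)propyl]oxocane | CC[C@H](O[Si](C)(C)C(C)(C)C)[C@H]1C[C@@H]2OC(c3ccc(OC)cc3)O[C@@H]2C[C@@H](O[Si](C)(C)C(C)(C)C)[C@@H](CC#C)O1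
A1 | alternative 1 | cis-2,8-disubstituted (Z)-oxoc-4-ene with a 2-(benzyloxy)ethyl arm at C6, triisopropylsilyl ethers at C7 and C13 and the C9=C10 double bond | c1ccccc1COCC[C@H]1O[C@@H]([C@H](CC)O[Si](C(C)C)(C(C)C)C(C)C)C/C=C\C[C@H]1O[Si](C(C)C)(C(C)C)C(C)C
A2 | alternative 2 | oxocane 7,13-diacetate with benzyl ethers at C9 and C10 and a 2-(tert-butyldiphenylsilyloxy)ethyl arm at C6 | CC(C)(C)[Si](c1ccccc1)(c1ccccc1)OCC[C@H]1O[C@@H]([C@H](CC)OC(C)=O)C[C@H](OCc2ccccc2)[C@H](OCc2ccccc2)C[C@H]1OC(C)=O
A3 | alternative 3 | (Z)-8-[(1S)-1-(TBS-oxy)propyl]-3,4,7,8-tetrahydro-2H-oxocin-2-one (C6 lactone, C9=C10 double bond) | O=C1CC/C=C\C[C@H]([C@H](CC)O[Si](C)(C)C(C)(C)C)O1
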